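The cyclohexenone ring is cut between C2 and C3 and between C4 and C5. Its C3 enol-ether carbon with the 3-OMe group is read as the carbonyl carbon of a methyl ester, whose α-carbon is the ketal carbon C4; C5–C6–C1–C2 is a γ-bromo acyl ylide. In one pot the C4 carbanion of an α-aryloxy-α-phenylthio ester is alkylated at C5 and the ylide then olefinates the ester carbonyl, so the ester methoxy becomes the 3-OMe of the vinylogous ester. Sulfur at C4 is a temporary activating group: it is later exchanged for OMe under control of the C6 allyl centre, itself set by Pd-catalysed asymmetric allylation.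

Key step: step 6

Ring numbering used throughout: C1 (C=O), C2 (=CH), C3 (C–OMe), C4 (ketal carbon), C5 (CH2), C6 (CH–allyl). The target is (4R,6S), with the aryloxy group cis and the 4-OMe trans to the C6 allyl group.

Assumption: the sense of induction of the (R,R)-ligand in step 8 is assigned by analogy with related allyl enol carbonates; if C6 proves to be R, the (S,S)-ligand is used instead.

Step 1
Reactants: 1 3,4-dimethoxyphenol
Product: 2 4-(allyloxy)-1,2-dimethoxybenzene
Conditions: allyl bromide, K2CO3, acetone, reflux
Reagents that add atoms: allyl bromide C=CCBr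
Why: Williamson ether synthesis of the phenoxide with a reactive allylic bromide, no stereocentre involved.

Step 2
Reactants: 2 4-(allyloxy)-1,2-dimethoxybenzene
Product: 3 2-allyl-4,5-dimethoxyphenol
Conditions: N,N-diethylaniline, 200 °C
Reagents that add atoms: none
Why: Aromatic Claisen rearrangement ([3,3]) followed by tautomerisation, which should deliver the allyl group to the unhindered ortho position para to the meta-methoxy donor and not to the position flanked by OMe.

Step 3
Reactants: 4 methyl 2-(phenylthio)acetate
Product: 5 methyl 2-chloro-2-(phenylthio)acetate (racemic)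
Conditions: NCS, CH2Cl2, 0 °C to rt
Reagents that add atoms: N-chlorosuccinimide O=C1CCC(=O)N1Cl
Why: α-Chlorination of a sulfide through the chlorosulfonium/thionium ion (Pummerer-type), which stops at the monochloride of the ester-activated carbon.

Step 4
Reactants: 3 2-allyl-4,5-dimethoxyphenol; 5 methyl 2-chloro-2-(phenylthio)acetate
Product: 6 methyl 2-(2-allyl-4,5-dimethoxyphenoxy)-2-(phenylthio)acetate (racemic)
Conditions: K2CO3, acetone, 0 °C to rt
Reagents that add atoms: none
Why: The α-chloro sulfide is a thionium-ion precursor that is captured on oxygen by the phenoxide (O,S-acetal formation); the new centre is racemic and of no consequence because this carbon is made planar again twice later.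

Step 5
Reactants: 7 1,4-dibromobutan-2-one
Product: 9 4-bromo-1-(triphenyl-λ5-phosphanylidene)butan-2-one, via phosphonium bromide 8 (not isolated)
Conditions: PPh3, toluene, rt; then aq. Na2CO3, CH2Cl2, 0 °C; used at once
Reagents that add atoms: triphenylphosphine c1ccc(P(c2ccccc2)c2ccccc2)cc1
Why: Triphenylphosphine quaternises at the far more reactive α-bromo ketone carbon, and mild base removes the acidic P–CH2 proton to give the stabilised acyl ylide, whose deactivated carbonyl no longer promotes loss of HBr.

Step 6
Reactants: 6 methyl 2-(2-allyl-4,5-dimethoxyphenoxy)-2-(phenylthio)acetate; 9 4-bromo-1-(triphenyl-λ5-phosphanylidene)butan-2-one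
Product: 11 4-(2-allyl-4,5-dimethoxyphenoxy)-3-methoxy-4-(phenylthio)cyclohex-2-en-1-one (racemic), via keto-ylide 10 (not isolated)
Conditions: NaH, THF–DMF, 0 °C; 9, NaI (cat.), rt; then toluene, 110 °C
Reagents that add atoms: none
Why: Proposed new method: the sulfur- and ester-stabilised sodium enolate of 6 is C-alkylated by the primary bromide of 9 (SN2, C4–C5) to give ylide 10, whose ylide carbon then adds to the ester carbonyl, and the oxaphosphetane collapses to Ph3P=O and the C2=C3 enol ether, so the ester methoxy ends as the 3-OMe. The closest known reactions are the tandem conjugate addition/intramolecular Wittig annulations of vinyl- and butadienylphosphonium salts and the intramolecular Wittig olefination of ester carbonyls by stabilised ylides (chromone and tetronate syntheses). The six-membered ring closes by 6-exo-trig addition of the ylide carbon to the ester C=O followed by [2+2] cycloreversion. C4 is formed without control, which is intended, since it is made planar again in step 9. The step needs olefination to win over Claisen-type loss of methoxide (C-acylation of the ylide), which the two electron-withdrawing α-heteroatoms at C4, the non-enolisable quaternary α-carbon and the six-membered transition state should favour. E2 at the β-bromo ketone is not destructive, because the vinyl acyl ylide so formed can take up the same soft carbanion by conjugate addition and give the same adduct 10.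

Step 7
Reactants: 11 4-(2-allyl-4,5-dimethoxyphenoxy)-3-methoxy-4-(phenylthio)cyclohex-2-en-1-one
Product: 12 allyl 4-(2-allyl-4,5-dimethoxyphenoxy)-5-methoxy-4-(phenylthio)cyclohexa-1,5-dien-1-yl carbonate (racemic)
Conditions: NaHMDS, TMEDA, THF, −78 °C; allyl chloroformate
Reagents that add atoms: allyl chloroformate C=CCOC(=O)Cl
Why: Kinetic α'-deprotonation of the vinylogous ester at C6 (the enolate of the Stork–Danheiser alkylation) and O-acylation of the amine-solvated sodium enolate by the chloroformate should give the cross-conjugated enol carbonate.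

Step 8
Reactants: 12 allyl 4-(2-allyl-4,5-dimethoxyphenoxy)-5-methoxy-4-(phenylthio)cyclohexa-1,5-dien-1-yl carbonate
Product: 13 (6S)-6-allyl-4-(2-allyl-4,5-dimethoxyphenoxy)-3-methoxy-4-(phenylthio)cyclohex-2-en-1-one (mixture of the two C4 epimers)
Conditions: Pd2(dba)3·CHCl3 (cat.), (R,R)-ANDEN-phenyl bis(2-diphenylphosphinobenzamide) ligand (cat.), 1,4-dioxane, rt
Reagents that add atoms: none
Why: Pd-catalysed decarboxylative asymmetric allylic alkylation (Tsuji–Trost type) of the allyl enol carbonate: ionisation and loss of CO2 give a π-allyl-Pd/enolate pair that recombines regiospecifically at C6 inside the chiral pocket of the ligand, which should set C6 as S under catalyst control whatever the configuration at C4, while the neutral conditions protect the new tertiary α-centre from enolate exchange.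

Step 9
Reactants: 13 (6S)-6-allyl-4-(2-allyl-4,5-dimethoxyphenoxy)-3-methoxy-4-(phenylthio)cyclohex-2-en-1-one
Product: 14 (4R,6S)-6-allyl-4-(2-allyl-4,5-dimethoxyphenoxy)-3,4-dimethoxycyclohex-2-en-1-one
Conditions: AgOTf, MeOH, 2,6-di-tert-butyl-4-methylpyridine, 4 Å MS, CH2Cl2, −60 to −20 °C
Reagents that add atoms: methanol CO
Why: Silver(I) abstracts the thiolate (thioglycoside-type activation of an O,S-ketal) to give the aryloxy-stabilised oxocarbenium ion common to both C4 epimers, and methanol should add along the axial trajectory of the half-chair that holds the C6 allyl group pseudo-equatorial, that is anti to the allyl group (as in axial hydride delivery to 5-substituted cyclohex-2-enones), which sets C4 as R with the aryloxy group cis to allyl; the buffered thiophilic conditions should not re-ionise the O,O-ketal, so the kinetic result is kept.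

Compound list
1 | 3,4-dimethoxyphenol | COc1ccc(O)cc1OC | starting material
2 | 4-(allyloxy)-1,2-dimethoxybenzene | C=CCOc1ccc(OC)c(OC)c1 | intermediate
3 | 2-allyl-4,5-dimethoxyphenol | C=CCc1cc(OC)c(OC)cc1O | intermediate
4 | methyl 2-(phenylthio)acetate | COC(=O)CSc1ccccc1 | starting material
5 | methyl 2-chloro-2-(phenylthio)acetate (racemic) | COC(=O)C(Cl)Sc1ccccc1 | intermediate
6 | methyl 2-(2-allyl-4,5-dimethoxyphenoxy)-2-(phenylthio)acetate (racemic) | C=CCc1cc(OC)c(OC)cc1OC(Sc1ccccc1)C(=O)OC | intermediate
7 | 1,4-dibromobutan-2-one | BrCCC(=O)CBr | starting material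
8 | (4-bromo-2-oxobutyl)triphenylphosphonium bromide | [Br-].BrCCC(=O)C[P+](c1ccccc1)(c1ccccc1)c1ccccc1 | intermediate (not isolated)
9 | 4-bromo-1-(triphenyl-λ5-phosphanylidene)butan-2-one | BrCCC(=O)C=P(c1ccccc1)(c1ccccc1)c1ccccc1 | intermediate
10 | methyl 2-(2-allyl-4,5-dimethoxyphenoxy)-5-oxo-2-(phenylthio)-6-(triphenyl-λ5-phosphanylidene)hexanoate (racemic) | C=CCc1cc(OC)c(OC)cc1OC(Sc1ccccc1)(CCC(=O)C=P(c1ccccc1)(c1ccccc1)c1ccccc1)C(=O)OC | intermediate (not isolated)
11 | 4-(2-allyl-4,5-dimethoxyphenoxy)-3-methoxy-4-(phenylthio)cyclohex-2-en-1-one (racemic) | C=CCc1cc(OC)c(OC)cc1OC1(Sc2ccccc2)CCC(=O)C=C1OC | intermediate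
12 | allyl 4-(2-allyl-4,5-dimethoxyphenoxy)-5-methoxy-4-(phenylthio)cyclohexa-1,5-dien-1-yl carbonate (racemic) | C=CCOC(=O)OC1=CCC(Oc2cc(OC)c(OC)cc2CC=C)(Sc2ccccc2)C(OC)=C1 | intermediate
13 | (6S)-6-allyl-4-(2-allyl-4,5-dimethoxyphenoxy)-3-methoxy-4-(phenylthio)cyclohex-2-en-1-one (both C4 epimers) | C=CCc1cc(OC)c(OC)cc1OC1(Sc2ccccc2)C[C@H](CC=C)C(=O)C=C1OC | intermediate
14 | (4R,6S)-6-allyl-4-(2-allyl-4,5-dimethoxyphenoxy)-3,4-dimethoxycyclohex-2-en-1-one | C=CCc1cc(OC)c(OC)cc1O[C@]1(OC)C[C@H](CC=C)C(=O)C=C1OC | target

Total step count: 9. Longest linear sequence: 7 steps (steps 1, 2, 4, 6, 7, 8, 9).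

Steps most likely to fail

1. Step 6 (proposed new method). The ylide may be C-acylated by the ester with loss of methoxide instead of olefinating it, or the alkylation may stall at the hindered tertiary carbanion. The fallback uses known chemistry, sets out from 6 and comes back at 11. Base-catalysed Michael addition of 6 to methyl vinyl ketone (KOtBu cat., THF, 0 °C) gives the keto ester methyl 2-(2-allyl-4,5-dimethoxyphenoxy)-5-oxo-2-(phenylthio)hexanoate F1. Intramolecular Claisen (Dieckmann-type) condensation of the methyl ketone enolate onto the ester (KOtBu, THF) gives 4-(2-allyl-4,5-dimethoxyphenoxy)-4-(phenylthio)cyclohexane-1,3-dione F2. O-Methylation (K2CO3, dimethyl sulfate, acetone) gives 11 together with its regioisomeric enol ether 6-(2-allyl-4,5-dimethoxyphenoxy)-3-methoxy-6-(phenylthio)cyclohex-2-en-1-one F3. The two are separated by chromatography, and F3 is hydrolysed back to F2 with aqueous NaOH and recycled. The price of this fallback is that the regiochemistry of the enol ether is no longer fixed by construction.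

2. Step 9. Capture of the oxocarbenium ion by methanol may show poor facial selectivity (attack syn to the allyl group competing), which erodes the C4 configuration. The same ion can also lose a C5 proton and aromatise; the fallback does not remove that risk, because its first operation passes through an ion of the same type. The fallback sets out from 11 and comes back at 14. The methanolysis is run first on 11 (same silver conditions, no stereochemical demand) to give racemic 4-(2-allyl-4,5-dimethoxyphenoxy)-3,4-dimethoxycyclohex-2-en-1-one F4. Enol carbonate formation as in step 7 gives allyl 4-(2-allyl-4,5-dimethoxyphenoxy)-4,5-dimethoxycyclohexa-1,5-dien-1-yl carbonate F5. The allylation of step 8, under catalyst control at C6, should then give 14 and its C4 epimer (4S,6S)-6-allyl-4-(2-allyl-4,5-dimethoxyphenoxy)-3,4-dimethoxycyclohex-2-en-1-one F6. These are diastereomers and are separated on silica; at most half of the material ends as 14.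

3. Step 8. The ligand may discriminate poorly between the faces of the unsubstituted C6 enolate, or the tertiary α-centre may racemise through enolate exchange. The fallback sets out from 11 and comes back at 14. Stork–Danheiser α'-alkylation of 11 (LDA, THF, −78 °C; allyl bromide) gives racemic 6-allyl-4-(2-allyl-4,5-dimethoxyphenoxy)-3-methoxy-4-(phenylthio)cyclohex-2-en-1-one F7. Methanolysis as in step 9 sets the relative configuration and gives 14 together with its enantiomer (4S,6R)-6-allyl-4-(2-allyl-4,5-dimethoxyphenoxy)-3,4-dimethoxycyclohex-2-en-1-one F8. The two are separated by preparative chromatography on a chiral stationary phase.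

Further compounds
F1 | step 6 | methyl 2-(2-allyl-4,5-dimethoxyphenoxy)-5-oxo-2-(phenylthio)hexanoate (racemic) | C=CCc1cc(OC)c(OC)cc1OC(Sc1ccccc1)(CCC(C)=O)C(=O)OC
F2 | step 6 | 4-(2-allyl-4,5-dimethoxyphenoxy)-4-(phenylthio)cyclohexane-1,3-dione (racemic) | C=CCc1cc(OC)c(OC)cc1OC1(Sc2ccccc2)CCC(=O)CC1=O
F3 | step 6 | 6-(2-allyl-4,5-dimethoxyphenoxy)-3-methoxy-6-(phenylthio)cyclohex-2-en-1-one (racemic) | C=CCc1cc(OC)c(OC)cc1OC1(Sc2ccccc2)CCC(OC)=CC1=O
F4 | step 9 | 4-(2-allyl-4,5-dimethoxyphenoxy)-3,4-dimethoxycyclohex-2-en-1-one (racemic) | C=CCc1cc(OC)c(OC)cc1OC1(OC)CCC(=O)C=C1OC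
F5 | step 9 | allyl 4-(2-allyl-4,5-dimethoxyphenoxy)-4,5-dimethoxycyclohexa-1,5-dien-1-yl carbonate (racemic) | C=CCOC(=O)OC1=CCC(OC)(Oc2cc(OC)c(OC)cc2CC=C)C(OC)=C1
F6 | step 9 | (4S,6S)-6-allyl-4-(2-allyl-4,5-dimethoxyphenoxy)-3,4-dimethoxycyclohex-2-en-1-one | C=CCc1cc(OC)c(OC)cc1O[C@@]1(OC)C[C@H](CC=C)C(=O)C=C1OC
F7 | step 8 | 6-allyl-4-(2-allyl-4,5-dimethoxyphenoxy)-3-methoxy-4-(phenylthio)cyclohex-2-en-1-one (racemic, both C4 epimers) | C=CCc1cc(OC)c(OC)cc1OC1(Sc2ccccc2)CC(CC=C)C(=O)C=C1OC
F8 | step 8 | (4S,6R)-6-allyl-4-(2-allyl-4,5-dimethoxyphenoxy)-3,4-dimethoxycyclohex-2-en-1-one | C=CCc1cc(OC)c(OC)cc1O[C@@]1(OC)C[C@@H](CC=C)C(=O)C=C1OC
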